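**Plan**

- Backwards, ring B is first returned to a 1,4-cyclohexadiene (two H back on C2' and C5') and then cut at C1'–C2' and C5'–C6' into 2-ethynyl-5,7,8-trimethoxychromone and 2,3-dimethoxybuta-1,3-diene.
- This works because ring B (C1'–C6') carries only two methoxy groups, on the neighbouring carbons C3' and C4', which are the inner carbons of a symmetric diene; C1' and C6' can be the two carbons of an alkyne on C2 of ring C.
- The alkyne is cut at C1'≡C6' back to the C2 aldehyde and that to a C2 methyl group; ring C is cut at O1–C2 and C2–C3 (cyclodehydration, Claisen condensation) and the acetyl group at C4–C4a, leaving 1,2,3,5-tetramethoxybenzene.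
- Forward: ring A is bought, ring C closes in step 2, the alkyne is installed in steps 3 and 4, ring B closes last by [4+2] cycloaddition and is aromatised with DDQ.
- Stereochemistry: the target has no stereocentre and no stereogenic double bond; the only sp3 ring carbons made on the way are CH2 groups that vanish on aromatisation.

Key step: step 5

Assumption: in step 1 AlCl3 is taken to cleave the methoxy group flanked by the new acetyl group and a second methoxy group, as in other 2,3-dialkoxyaryl ketones; fod in step 5 is 6,6,7,7,8,8,8-heptafluoro-2,2-dimethyl-3,5-octanedionate.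

**Route**

Step 1
Reactants: 1 1,2,3,5-tetramethoxybenzene
Product: 3 1-(2-hydroxy-3,4,6-trimethoxyphenyl)ethan-1-one, via 1-(2,3,4,6-tetramethoxyphenyl)ethan-1-one 2 (not isolated)
Conditions: AcCl (1.2 equiv), AlCl3 (2.5 equiv), Et2O, 0 °C to rt; aqueous work-up
Reagents that add atoms: acetyl chloride, CC(Cl)=O
Why: Friedel–Crafts acylation should occur at one of the two equivalent free ring positions, each activated by two ortho and one para methoxy groups, and the AlCl3 held on the new carbonyl should then cleave the neighbouring C2 methyl ether through a six-membered chelate (ortho-selective Lewis acid demethylation), this methoxy group being the one twisted out of the ring plane by its two neighbours.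

Step 2
Reactants: 3 1-(2-hydroxy-3,4,6-trimethoxyphenyl)ethan-1-one
Product: 5 5,7,8-trimethoxy-2-methyl-4H-chromen-4-one, via 1-(2-hydroxy-3,4,6-trimethoxyphenyl)butane-1,3-dione 4 (not isolated)
Conditions: NaH (4 equiv), EtOAc (excess), THF, reflux; aq. HCl quench; then H2SO4 (cat.), AcOH, 100 °C
Reagents that add atoms: ethyl acetate, CCOC(C)=O
Why: Claisen condensation of the ketone enolate (formed beside the phenoxide) with ethyl acetate is pulled forward by deprotonation of the 1,3-diketone, and under acid the phenol should add to the distal carbonyl (6-exo-trig) and lose water to close ring C, the classical 2-methylchromone synthesis.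

Step 3
Reactants: 5 5,7,8-trimethoxy-2-methyl-4H-chromen-4-one
Product: 6 5,7,8-trimethoxy-4-oxo-4H-chromene-2-carbaldehyde
Conditions: SeO2 (1.5 equiv), xylene, 140 °C
Reagents that add atoms: selenium dioxide, O=[Se]=O
Why: Riley oxidation, in which the C2 methyl group, vinylogously alpha to the C4 carbonyl, reacts with SeO2 like the methyl group of an aryl methyl ketone (ene reaction, [2,3]-sigmatropic shift, loss of selenium and water), a conversion known for 2-methylchromones, while the methoxyarene is inert to SeO2.

Step 4
Reactants: 6 5,7,8-trimethoxy-4-oxo-4H-chromene-2-carbaldehyde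
Product: 7 2-ethynyl-5,7,8-trimethoxy-4H-chromen-4-one
Conditions: dimethyl (1-diazo-2-oxopropyl)phosphonate (1.3 equiv), K2CO3 (2 equiv), MeOH/THF, 0 °C to rt
Reagents that add atoms: dimethyl (1-diazo-2-oxopropyl)phosphonate, CC(=O)C(=[N+]=[N-])P(=O)(OC)OC
Why: Ohira–Bestmann variant of the Seyferth–Gilbert homologation, in which methanolysis of the acetyl group frees the anion of dimethyl (diazomethyl)phosphonate, which adds to the aldehyde, loses dimethyl phosphate in a Horner–Wadsworth–Emmons-type step and then N2, the alkylidene carbene giving the terminal alkyne by 1,2-hydrogen shift; the aldehyde is by far the most electrophilic site at 0 °C, so the pyranone ring should survive the carbonate.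

Step 5
Reactants: 7 2-ethynyl-5,7,8-trimethoxy-4H-chromen-4-one; 8 2,3-dimethoxybuta-1,3-diene
Product: 9 2-(4,5-dimethoxycyclohexa-1,4-dien-1-yl)-5,7,8-trimethoxy-4H-chromen-4-one
Conditions: 8 (4 equiv), Eu(fod)3 (10 mol%), BHT (cat.), PhMe, 110 °C, sealed tube; filtration through basic Al2O3
Reagents that add atoms: none
Why: The electron-rich s-cis diene 8 and the terminal alkyne of 7 should combine in a thermal, concerted, suprafacial [4+2] cycloaddition (diene HOMO, alkyne LUMO), the alkyne being polarised through C2=C3 by the C4 carbonyl and further by the oxophilic europium chelate, which binds the C4 carbonyl and C5 methoxy oxygens and is mild enough to leave enol ethers intact. The closest known reaction type is the Diels–Alder reaction of carbonyl-conjugated alkynes (ynones, propiolates) with 2,3-dialkoxybutadienes, which gives 1,4-cyclohexadienes that are aromatised afterwards. Ring B closes as a six-membered carbocycle by intermolecular cycloaddition, both new bonds (C1'–C2' and C5'–C6') forming in one step, one at each end of the diene. No stereocentre arises, since the two new sp3 carbons are CH2 groups. The step needs periselectivity for the alkyne over the C2=C3 bond, which is secured because the unhindered terminal alkyne is a far better dienophile than a trisubstituted vinylogous-ester alkene that would have to give up the pyranone conjugation and form a quaternary carbon; regiochemistry is not in question because 8 is symmetric, so the methoxy groups must end up on C3' and C4'. Excess diene, BHT and a neutral aprotic medium should keep diene polymerisation and enol ether hydrolysis from outrunning the cycloaddition.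

Step 6
Reactants: 9 2-(4,5-dimethoxycyclohexa-1,4-dien-1-yl)-5,7,8-trimethoxy-4H-chromen-4-one
Product: 10 isosinensetin, 2-(3,4-dimethoxyphenyl)-5,7,8-trimethoxy-4H-chromen-4-one
Conditions: DDQ (1.1 equiv), PhMe, rt
Reagents that add atoms: none
Why: Oxidative aromatisation, in which DDQ takes a hydride from a doubly allylic CH2 group to give an oxygen-stabilised cyclohexadienyl cation that loses a proton, the gain of aromaticity in ring B driving the reaction at room temperature, where the chromone and the aryl methyl ethers do not react with the quinone.

**Compound list**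

1 | 1,2,3,5-tetramethoxybenzene | COc1cc(OC)c(OC)c(OC)c1 | starting material
2 | 1-(2,3,4,6-tetramethoxyphenyl)ethan-1-one | CC(=O)c1c(OC)cc(OC)c(OC)c1OC | intermediate
3 | 1-(2-hydroxy-3,4,6-trimethoxyphenyl)ethan-1-one | CC(=O)c1c(OC)cc(OC)c(OC)c1O | intermediate
4 | 1-(2-hydroxy-3,4,6-trimethoxyphenyl)butane-1,3-dione | CC(=O)CC(=O)c1c(OC)cc(OC)c(OC)c1O | intermediate
5 | 5,7,8-trimethoxy-2-methyl-4H-chromen-4-one | Cc1cc(=O)c2c(OC)cc(OC)c(OC)c2o1 | intermediate
6 | 5,7,8-trimethoxy-4-oxo-4H-chromene-2-carbaldehyde | O=Cc1cc(=O)c2c(OC)cc(OC)c(OC)c2o1 | intermediate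
7 | 2-ethynyl-5,7,8-trimethoxy-4H-chromen-4-one | C#Cc1cc(=O)c2c(OC)cc(OC)c(OC)c2o1 | intermediate
8 | 2,3-dimethoxybuta-1,3-diene | COC(=C)C(=C)OC | starting material
9 | 2-(4,5-dimethoxycyclohexa-1,4-dien-1-yl)-5,7,8-trimethoxy-4H-chromen-4-one | COC1=C(OC)CC(c2cc(=O)c3c(OC)cc(OC)c(OC)c3o2)=CC1 | intermediate
10 | isosinensetin, 2-(3,4-dimethoxyphenyl)-5,7,8-trimethoxy-4H-chromen-4-one | COc1ccc(-c2cc(=O)c3c(OC)cc(OC)c(OC)c3o2)cc1OC | target

**Step count and risks**

Total steps: 6. Longest linear sequence: 6 steps (1 to 10).

Steps most likely to fail:

Step 5. The alkyne is activated only through the vinylogous link to the C4 carbonyl, so the cycloaddition may be slower than thermal oligomerisation of the diene, and the enol ether units may hydrolyse on the Lewis acid. The fallback gives up the late construction of ring B and brings it in ready-made; it sets out from 3 and rejoins the route at 10. Phenol 3 would be acylated with 3,4-dimethoxybenzoyl chloride in pyridine to give 2-acetyl-3,5,6-trimethoxyphenyl 3,4-dimethoxybenzoate F1. KOH in pyridine at 50 °C should then move the aroyl group from oxygen to the enolate carbon (Baker–Venkataraman rearrangement) to give 1-(3,4-dimethoxyphenyl)-3-(2-hydroxy-3,4,6-trimethoxyphenyl)propane-1,3-dione F2. H2SO4 (cat.) in AcOH at 100 °C would close ring C by cyclodehydration and give 10.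

Step 4. Methanol or methoxide may add in conjugate fashion to the electron-poor enyne or attack C2 and open the pyranone ring, before or after the homologation. The fallback replaces the diazo homologation by olefination and elimination in aprotic media; it sets out from 6 and returns at 7. A Wittig reaction of 6 with bromomethylenetriphenylphosphorane, made from (bromomethyl)triphenylphosphonium bromide and KOtBu in THF at −78 °C, should give (Z)-2-(2-bromovinyl)-5,7,8-trimethoxy-4H-chromen-4-one F3. Anti elimination of HBr with TBAF in DMF would then give 7.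

Step 3. The oxidation may stall or run on to the carboxylic acid, and colloidal selenium may be carried through. The fallback builds the C2 carbon at the ester oxidation level and bypasses 5; it sets out from 3 and returns at 6. Claisen condensation of 3 with diethyl oxalate (NaOEt, EtOH) should give ethyl 4-(2-hydroxy-3,4,6-trimethoxyphenyl)-2,4-dioxobutanoate F4. Acid cyclodehydration (HCl, EtOH, reflux) would give ethyl 5,7,8-trimethoxy-4-oxo-4H-chromene-2-carboxylate F5. NaBH4 in MeOH/THF at 0 °C should reduce the activated ester to 2-(hydroxymethyl)-5,7,8-trimethoxy-4H-chromen-4-one F6, and MnO2 in CH2Cl2 would oxidise this allylic-type alcohol to 6.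

**Further compounds**

F1 | step 5 | 2-acetyl-3,5,6-trimethoxyphenyl 3,4-dimethoxybenzoate | CC(=O)c1c(OC)cc(OC)c(OC)c1OC(=O)c1ccc(OC)c(OC)c1
F2 | step 5 | 1-(3,4-dimethoxyphenyl)-3-(2-hydroxy-3,4,6-trimethoxyphenyl)propane-1,3-dione | COc1ccc(C(=O)CC(=O)c2c(OC)cc(OC)c(OC)c2O)cc1OC
F3 | step 4 | (Z)-2-(2-bromovinyl)-5,7,8-trimethoxy-4H-chromen-4-one | Br/C=C\c1cc(=O)c2c(OC)cc(OC)c(OC)c2o1
F4 | step 3 | ethyl 4-(2-hydroxy-3,4,6-trimethoxyphenyl)-2,4-dioxobutanoate | CCOC(=O)C(=O)CC(=O)c1c(OC)cc(OC)c(OC)c1O
F5 | step 3 | ethyl 5,7,8-trimethoxy-4-oxo-4H-chromene-2-carboxylate | CCOC(=O)c1cc(=O)c2c(OC)cc(OC)c(OC)c2o1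
F6 | step 3 | 2-(hydroxymethyl)-5,7,8-trimethoxy-4H-chromen-4-one | OCc1cc(=O)c2c(OC)cc(OC)c(OC)c2o1
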